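Do not book J against the L charged, as the tables print it: Sunday's flask holds less G (0.445 M) than L (0.89 M), so keep its books on G, the limiting reagent.

| flask | L | G | remark | time |
|---|---|---|---|---|
| eta | 0.89 M | 0.38 M | run made earlier |  |
| gamma | 0.89 M | 0.70 M | run made earlier |  |
| epsilon | 0.89 M | 1.3 M | run made earlier |  |
| Tuesday's | 0.89 M | 1.07 M |  | 12 min |
| Friday's | 0.89 M | 0.712 M |  | 12 min |
| Sunday's | 0.89 M | 0.445 M |  | 12 min |

| run | time / min | J / % | Z / % | L / % |
|---|---|---|---|---|
| eta | 1.50 | 24 | 2 | 49 |
| eta | 3.00 | 28 | 0 | 47 |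
| eta | 5.00 | 30 | 4 | 44 |
| eta | 6.00 | 31 | 2 | 45 |
| gamma | 0.500 | 20 | 3 | 54 |
| gamma | 1.00 | 31 | 5 | 45 |
| gamma | 2.50 | 35 | 8 | 35 |
| gamma | 6.00 | 40 | 5 | 27 |
| epsilon | 1.50 | 40 | 16 | 23 |
| epsilon | 3.00 | 35 | 16 | 15 |
| epsilon | 5.00 | 34 | 17 | 11 |
| epsilon | 6.00 | 31 | 14 | 12 |

(each reading ± 1.5 percentage points)



- which of these holds the largest part of the L at the end of Tuesday's (J / Z / L)
- which of these holds the largest part of the L at the end of Friday's (J / Z / L)
- which of these holds the largest part of the L at the end of Sunday's (J / Z / L)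
- J at the end of Sunday's, in percent of the L charged

Open the ledger with the charge ratio cG/cL, which gives the G charged in percent of the L, on the same scale as the J column. J holds one G and Z holds two, so enter J first and call the rest the G tax, 27.4% in the eta run, the share of the charged G that does not stand as J at a run's last reading. Take that reading as the closing entry, since eta's J reads 30% and then 31% at its last two; gamma's reads 35% and then 40%, so its entry is less sure. Eta charges 42.7% and closes with J at 31%. Gamma charges 78.7%, closes with J at 40%, and pays 49.1%. Between these two runs the tax, as read, rises by 0.605 per equivalent of G. Sunday's charges 50.0%, so draw the line to a tax of 31.8%, which leaves J at 34.1%.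

The forecast names J for Tuesday's, J for Friday's and L for Sunday's, with J at 33.5% on Sunday's, slightly below this reckoning. Its ground is that Sunday's “lies just above eta”.

The flask gives J for Tuesday's, J for Friday's and L for Sunday's, with J at 32.3% on Sunday's.

    L + G → J (k = 0.0200 M⁻¹ s⁻¹)
    G + J → Z (k = 0.0120 M⁻¹ s⁻¹)
    Z ⇌ D (K = 3.10, k = 0.0130 s⁻¹)
    L ⇌ E (K = 0.450, k = 0.460 s⁻¹)

Sunday's books close at 50.0% of the L: J at 32.3%, plus twice Z at 2.17%, plus twice D at 6.68%, with free G at 0.0387% of its own charge. The tax paid is 35.4%, against 31.8% on the line. Now take a neighbouring flask, Sunday's with 0.76 M of G, which charges 85.4%. The same line, carried past gamma's charge, gives a tax of 53.2% and J at 40.0%. That flask holds J at 39.2%.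

Readings and results stem from a simulated flask from invented constants; noise was put on by code.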